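The depside is cut at its aryl ester into ring B (benzyl olivetolate, O-methylated at C2 after coupling) and ring A, 2,4-dimethoxy-6-propylbenzoic acid. The route rests on making ring A from a 2-pyrone and exploits its 1-carboxy-2,4-dimethoxy-6-propyl pattern: methyl 4-methoxy-2-oxo-6-propyl-2H-pyran-5-carboxylate already holds the C1 ester, C2 methoxy and C6 propyl on pyrone C5, C4 and C6. An inverse-demand Diels–Alder reaction with 1,1-dimethoxyethene forms ring A bonds C3–C4 and C5–C6; loss of CO2 and methanol then aromatizes the adduct, supplying C4 with its methoxy group and the bare C5 in one operation.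

Key step: step 5

Remark: ring A is the acyl ring (C1 bears the ester carbonyl) and ring B is the pentyl-bearing ring (C1 bears CO2H).
Remark: ring B is bought as olivetolic acid; direct carboxylation of olivetol is left out because the carboxyl group could enter at C2 as well as at C4 of the resorcinol.
Remark: 3 is drawn as its triketo form; it should be largely enolized, so its formal stereocentre is labile and left undefined. Bridged lactone 8 is racemic and both of its stereocentres vanish within the same step.

Step 1
Reactants: 1 dimethyl 3-oxopentanedioate; 2 butanoyl chloride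
Product: 3 dimethyl 2-butanoyl-3-oxopentanedioate
Conditions: MgCl2, pyridine, CH2Cl2, 0 °C to rt; 2 (1.0 equiv)
Reagents that add atoms: none
Why: Magnesium-mediated soft enolization and C-acylation of a β-keto ester, in which the magnesium chelate is acylated on carbon by the acid chloride and holds the product as its enolate, so that one equivalent of 2 should give monoacylation.

Step 2
Reactants: 3 dimethyl 2-butanoyl-3-oxopentanedioate
Product: 4 methyl 4-hydroxy-2-oxo-6-propyl-2H-pyran-5-carboxylate
Conditions: conc. H2SO4, 0 °C to rt; then ice-water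
Reagents that add atoms: none
Why: Acid-catalysed lactonization (intramolecular transesterification) in which the enol oxygen of the butanoyl ketone closes onto the remote CH2–CO2Me ester (6-exo-trig, the only ring size open to this tricarbonyl compound) and loss of methanol gives the 4-hydroxy-2-pyrone.

Step 3
Reactants: 4 methyl 4-hydroxy-2-oxo-6-propyl-2H-pyran-5-carboxylate
Product: 5 methyl 4-methoxy-2-oxo-6-propyl-2H-pyran-5-carboxylate
Conditions: Me2SO4, K2CO3, acetone, reflux
Reagents that add atoms: dimethyl sulfate, COS(=O)(=O)OC
Why: Williamson-type O-methylation of a vinylogous carboxylic acid under the standard conditions by which 4-hydroxy-2-pyrones give the 4-methoxy-2-pyrone and not the 2-methoxy-4-pyrone isomer.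

Step 4
Reactants: 6 2-bromo-1,1-dimethoxyethane
Product: 7 1,1-dimethoxyethene
Conditions: KOtBu, no solvent, 90 to 130 °C, product distilled out; redistilled from Na
Reagents that add atoms: none
Why: E2 dehydrobromination of a bromoacetal by a hindered alkoxide, the classical ketene acetal preparation, with the volatile product leaving the base by distillation as it forms.

Step 5
Reactants: 5 methyl 4-methoxy-2-oxo-6-propyl-2H-pyran-5-carboxylate; 7 1,1-dimethoxyethene
Product: 10 methyl 2,4-dimethoxy-6-propylbenzoate, via bridged lactone 8 (not isolated), via dimethoxycyclohexadiene 9 (not isolated)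
Conditions: 7 (5 equiv), toluene, sealed tube, 140 °C; then cat. TsOH, CH2Cl2, rt
Reagents that add atoms: none
Why: The nucleophilic CH2 of 7 bonds to pyrone C6 while its acetal carbon bonds to pyrone C3, an asynchronous inverse-electron-demand [4+2] cycloaddition across C3 and C6 that closes the carbocycle as the 2-oxabicyclo[2.2.2]octenone 8. Retro-[4+2] loss of CO2 from 8 gives the 4,4-dimethoxycyclohexadiene 9, and 1,2-elimination of methanol (finished by the acid treatment if needed) aromatizes it to 10. The closest known reaction type is the Diels–Alder/decarboxylation of 5-carboalkoxy- and 3-carboalkoxy-2-pyrones with ketene acetals to give alkoxybenzoates. The two bridgehead stereocentres of 8 are fixed relative to each other by the bicycle and are destroyed on aromatization, so no stereocontrol is required. The selectivity needed is regiochemical and is secured by polarization: C6 is the acceptor terminus, conjugated to both the C5 ester and the lactone carbonyl, and C3 is the donor terminus as the β-carbon of the C4 enol ether, whereas the reverse orientation would lead to the 2,5-dimethoxy isomer. Because the C4 methoxy group makes the diene less electron-poor than a simple coumalate, excess dienophile, base-washed glass and sealed-tube heating are specified.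

Step 6
Reactants: 10 methyl 2,4-dimethoxy-6-propylbenzoate
Product: 11 2,4-dimethoxy-6-propylbenzoic acid
Conditions: KOH, DMSO/H2O, 100 °C; then cold 1 M HCl to pH 3
Reagents that add atoms: potassium hydroxide, [K+].[OH-]
Why: Saponification (BAc2) of a doubly ortho-substituted benzoate by poorly solvated hydroxide in aqueous DMSO, to which the aryl methyl ethers are inert, with cold acidification to avoid protodecarboxylation of the electron-rich acid.

Step 7
Reactants: 12 olivetolic acid (2,4-dihydroxy-6-pentylbenzoic acid)
Product: 13 benzyl 2,4-dihydroxy-6-pentylbenzoate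
Conditions: BnBr, KHCO3, DMF, rt
Reagents that add atoms: benzyl bromide, BrCc1ccccc1
Why: SN2 alkylation of the carboxylate, since KHCO3 deprotonates only the carboxylic acid and leaves both phenols free, at a temperature low enough to avoid decarboxylation of the β-resorcylic acid.

Step 8
Reactants: 11 2,4-dimethoxy-6-propylbenzoic acid; 13 benzyl 2,4-dihydroxy-6-pentylbenzoate
Product: 15 benzyl 4-[(2,4-dimethoxy-6-propylbenzoyl)oxy]-2-hydroxy-6-pentylbenzoate, via mixed anhydride 14 (not isolated)
Conditions: (CF3CO)2O, toluene, rt
Reagents that add atoms: none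
Why: Esterification through a mixed trifluoroacetic anhydride, the standard depside coupling for hindered electron-rich benzoic acids, in which only the C4 hydroxyl of 13 is acylated because the C2 hydroxyl is hydrogen-bonded to the adjacent benzyl ester carbonyl.

Step 9
Reactants: 15 benzyl 4-[(2,4-dimethoxy-6-propylbenzoyl)oxy]-2-hydroxy-6-pentylbenzoate
Product: 16 benzyl 4-[(2,4-dimethoxy-6-propylbenzoyl)oxy]-2-methoxy-6-pentylbenzoate
Conditions: MeI, K2CO3, dry acetone, reflux
Reagents that add atoms: iodomethane, CI
Why: Williamson ether synthesis on the remaining hydrogen-bonded phenol, in a dry medium without hydroxide or alkoxide, where the depside carbonyl is shielded by its two ortho substituents and both esters should survive.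

Step 10
Reactants: 16 benzyl 4-[(2,4-dimethoxy-6-propylbenzoyl)oxy]-2-methoxy-6-pentylbenzoate
Product: 17 4-[(2,4-dimethoxy-6-propylbenzoyl)oxy]-2-methoxy-6-pentylbenzoic acid
Conditions: H2 (1 atm), 10% Pd/C, EtOAc, rt
Reagents that add atoms: none
Why: Hydrogenolysis of the benzylic C–O bond over Pd/C frees the carboxylic acid under neutral conditions that affect neither the aryl ester nor the aryl ethers.

Compound list
1 | dimethyl 3-oxopentanedioate | COC(=O)CC(=O)CC(=O)OC | starting material
2 | butanoyl chloride | CCCC(=O)Cl | starting material
3 | dimethyl 2-butanoyl-3-oxopentanedioate (labile centre, racemic/enolized) | CCCC(=O)C(C(=O)OC)C(=O)CC(=O)OC | intermediate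
4 | methyl 4-hydroxy-2-oxo-6-propyl-2H-pyran-5-carboxylate | CCCC1=C(C(=O)OC)C(O)=CC(=O)O1 | intermediate
5 | methyl 4-methoxy-2-oxo-6-propyl-2H-pyran-5-carboxylate | CCCC1=C(C(=O)OC)C(OC)=CC(=O)O1 | intermediate
6 | 2-bromo-1,1-dimethoxyethane | COC(CBr)OC | starting material
7 | 1,1-dimethoxyethene | C=C(OC)OC | intermediate
8 | methyl (1RS,4RS)-5,8,8-trimethoxy-3-oxo-1-propyl-2-oxabicyclo[2.2.2]oct-5-ene-6-carboxylate (racemic; one enantiomer drawn) | CCC[C@@]12OC(=O)[C@@H](C(OC)=C1C(=O)OC)C(OC)(OC)C2 | intermediate (not isolated)
9 | methyl 4,4,6-trimethoxy-2-propylcyclohexa-1,5-diene-1-carboxylate | CCCC1=C(C(=O)OC)C(OC)=CC(OC)(OC)C1 | intermediate (not isolated)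
10 | methyl 2,4-dimethoxy-6-propylbenzoate | CCCc1cc(OC)cc(OC)c1C(=O)OC | intermediate
11 | 2,4-dimethoxy-6-propylbenzoic acid | CCCc1cc(OC)cc(OC)c1C(=O)O | intermediate
12 | olivetolic acid (2,4-dihydroxy-6-pentylbenzoic acid) | CCCCCc1cc(O)cc(O)c1C(=O)O | starting material
13 | benzyl 2,4-dihydroxy-6-pentylbenzoate | CCCCCc1cc(O)cc(O)c1C(=O)OCc1ccccc1 | intermediate
14 | 2,4-dimethoxy-6-propylbenzoic trifluoroacetic anhydride | CCCc1cc(OC)cc(OC)c1C(=O)OC(=O)C(F)(F)F | intermediate (not isolated)
15 | benzyl 4-[(2,4-dimethoxy-6-propylbenzoyl)oxy]-2-hydroxy-6-pentylbenzoate | CCCCCc1cc(OC(=O)c2c(CCC)cc(OC)cc2OC)cc(O)c1C(=O)OCc1ccccc1 | intermediate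
16 | benzyl 4-[(2,4-dimethoxy-6-propylbenzoyl)oxy]-2-methoxy-6-pentylbenzoate | CCCCCc1cc(OC(=O)c2c(CCC)cc(OC)cc2OC)cc(OC)c1C(=O)OCc1ccccc1 | intermediate
17 | 4-[(2,4-dimethoxy-6-propylbenzoyl)oxy]-2-methoxy-6-pentylbenzoic acid (CNP0590692.0, achiral) | CCCCCc1cc(OC(=O)c2c(CCC)cc(OC)cc2OC)cc(OC)c1C(=O)O | target

Total step count: 10. Longest linear sequence: 8 steps (1, 2, 3, 5, 6, 8, 9, 10) from dimethyl 3-oxopentanedioate.

Steps most likely to fail

Step 5. The cycloaddition may be too slow, because the C4 methoxy group reduces the electron deficiency of the diene, while the ketene acetal oligomerizes or is consumed by traces of acid at the temperature needed; addition in the reverse orientation is a lesser concern. The fallback takes ring A from an existing arene instead of building it. It sets out from butanoyl chloride 2. Acylation of commercial 3,5-dimethoxyphenylmagnesium chloride with 2 (cat. Fe(acac)3, THF, −78 °C) should give 1-(3,5-dimethoxyphenyl)butan-1-one F1. Wolff–Kishner reduction (N2H4·H2O, KOH, diethylene glycol, 200 °C) should give 1,3-dimethoxy-5-propylbenzene F2. Bromination with N-bromosuccinimide in MeCN at 0 °C should enter para to one methoxy group and ortho to the propyl group, giving 2-bromo-1,5-dimethoxy-3-propylbenzene F3. Bromine–lithium exchange (n-BuLi, THF, −78 °C) gives (2,4-dimethoxy-6-propylphenyl)lithium F4, and quenching with CO2 followed by acid work-up comes back to the route at acid 11.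

Step 9. Under carbonate base the phenoxide of 15, or adventitious hydroxide, may attack the depside carbonyl (acyl transfer or cleavage of the aryl ester), or the hydrogen-bonded phenol may alkylate too slowly. The fallback installs the C2 methyl ether before the depside bond is made. It sets out from benzyl ester 13. Allyl bromide with one equivalent of K2CO3 in acetone should alkylate only the free C4 hydroxyl, giving benzyl 2-hydroxy-6-pentyl-4-(prop-2-en-1-yloxy)benzoate F5. MeI/K2CO3 in DMF then gives benzyl 2-methoxy-6-pentyl-4-(prop-2-en-1-yloxy)benzoate F6. Allyl transfer to morpholine with cat. Pd(PPh3)4 in THF gives benzyl 4-hydroxy-2-methoxy-6-pentylbenzoate F7. Coupling of F7 with acid 11 under the conditions of step 8 (again through mixed anhydride 14) comes back to the route at 16.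

Step 6. Hydroxide attack at the doubly ortho-substituted carbonyl may stall, and prolonged heating or the acid work-up may cause decarboxylation of the electron-rich acid or partial ether cleavage. The fallback replaces substitution at the hindered carbonyl by a reduction–oxidation detour. It sets out from ester 10. LiAlH4 in refluxing THF should give (2,4-dimethoxy-6-propylphenyl)methanol F8, and MnO2 in CH2Cl2 should give 2,4-dimethoxy-6-propylbenzaldehyde F9. Pinnick oxidation (NaClO2, NaH2PO4, 2-methylbut-2-ene, t-BuOH/H2O) comes back to the route at acid 11.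

Further compounds
F1 | step 5 | 1-(3,5-dimethoxyphenyl)butan-1-one | CCCC(=O)c1cc(OC)cc(OC)c1
F2 | step 5 | 1,3-dimethoxy-5-propylbenzene | CCCc1cc(OC)cc(OC)c1
F3 | step 5 | 2-bromo-1,5-dimethoxy-3-propylbenzene | CCCc1cc(OC)cc(OC)c1Br
F4 | step 5 | (2,4-dimethoxy-6-propylphenyl)lithium | CCCc1cc(OC)cc(OC)c1[Li]
F5 | step 9 | benzyl 2-hydroxy-6-pentyl-4-(prop-2-en-1-yloxy)benzoate | CCCCCc1cc(OCC=C)cc(O)c1C(=O)OCc1ccccc1
F6 | step 9 | benzyl 2-methoxy-6-pentyl-4-(prop-2-en-1-yloxy)benzoate | CCCCCc1cc(OCC=C)cc(OC)c1C(=O)OCc1ccccc1
F7 | step 9 | benzyl 4-hydroxy-2-methoxy-6-pentylbenzoate | CCCCCc1cc(O)cc(OC)c1C(=O)OCc1ccccc1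
F8 | step 6 | (2,4-dimethoxy-6-propylphenyl)methanol | CCCc1cc(OC)cc(OC)c1CO
F9 | step 6 | 2,4-dimethoxy-6-propylbenzaldehyde | CCCc1cc(OC)cc(OC)c1C=O
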